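**Retrosynthetic overview**

1. Ciwujiatone 11 ⇐ (+)-syringaresinol 9: one of the two equivalent benzylic C–O bonds (C7'–O) is oxidised to the C7'=O ketone; ring A of 9 is the oxolane of the target.
2. 9 ⇐ achiral diene-diol 7: both oxolane rings and all stereocentres come from one catalytic asymmetric double hydroalkoxylation (C7–O and C7'–O bonds); ring A closes first, then ring B.
3. 7 ⇐ diester 5 (ester reduction, O-deallylation) ⇐ double Stobbe condensation of O-allylsyringaldehyde 2 with diethyl succinate 3; 2 ⇐ syringaldehyde 1.

Assumption: lignan locants are used throughout (C7/C7' benzylic, C8/C8' the carbons joined through the succinate, C9/C9' the CH2O carbons), and the acid in step 5 is taken to be the enantiomer that gives the (7S,8R,7'S,8'R) series.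

**Route**

Step 1
Reactants: 1 syringaldehyde (4-hydroxy-3,5-dimethoxybenzaldehyde)
Product: 2 4-(allyloxy)-3,5-dimethoxybenzaldehyde
Conditions: allyl bromide (1.2 equiv), K2CO3 (1.5 equiv), DMF, 60 °C
Reagents that add atoms: allyl bromide C=CCBr
Why: Williamson O-alkylation (SN2) of the phenoxide; the allyl ether stops phenoxide deactivation of the aldehyde in step 2 and is later removed under neutral conditions; no stereocentre is formed.

Step 2
Reactants: 2 4-(allyloxy)-3,5-dimethoxybenzaldehyde (2.2 equiv); 3 diethyl succinate
Product: 5 dimethyl (2E,3E)-2,3-bis[(4-allyloxy-3,5-dimethoxyphenyl)methylidene]butanedioate, via dipotassium dicarboxylate 4 (not isolated)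
Conditions: KOt-Bu (4 equiv), t-BuOH, reflux; then evaporate, DMF, MeI (4 equiv), rt
Reagents that add atoms: iodomethane CI
Why: Stobbe condensation run twice (aldol addition, lactonisation to the paraconic ester, base-induced ring opening; the vinylogous dianion of the half-ester repeats the sequence), giving the thermodynamically preferred E geometry at both alkenes, followed by O-methylation of dicarboxylate 4 in the same flask; no stereocentre is formed.

Step 3
Reactants: 5 dimethyl (2E,3E)-2,3-bis[(4-allyloxy-3,5-dimethoxyphenyl)methylidene]butanedioate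
Product: 6 (2E,3E)-2,3-bis[(4-allyloxy-3,5-dimethoxyphenyl)methylidene]butane-1,4-diol
Conditions: i-Bu2AlH (5 equiv), CH2Cl2, −78 °C to 0 °C; aqueous KNaC4H4O6 work-up
Reagents that add atoms: none
Why: DIBAL-H 1,2-reduction of the two α,β-unsaturated esters to allylic alcohols at low temperature leaves the trisubstituted styrenes, their E geometry and the allyl ethers untouched; no stereocentre is formed.

Step 4
Reactants: 6 (2E,3E)-2,3-bis[(4-allyloxy-3,5-dimethoxyphenyl)methylidene]butane-1,4-diol
Product: 7 (2E,3E)-2,3-bis[(4-hydroxy-3,5-dimethoxyphenyl)methylidene]butane-1,4-diol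
Conditions: Pd(PPh3)4 (5 mol %), morpholine (6 equiv), degassed THF, rt
Reagents that add atoms: none
Why: Tsuji–Trost deallylation, in which zerovalent palladium ionises each aryl allyl ether to a π-allyl complex that morpholine captures, while the free allylic alcohols are not ionised under these neutral conditions; no stereocentre is formed.

Step 5
Reactants: 7 (2E,3E)-2,3-bis[(4-hydroxy-3,5-dimethoxyphenyl)methylidene]butane-1,4-diol
Product: 9 (+)-syringaresinol (7S,8R,7'S,8'R), via 4-arylidene oxolane 8 (not isolated)
Conditions: 3,3'-bis(2,4,6-triisopropylphenyl)-1,1'-binaphthyl-2,2'-diyl N-(trifluoromethylsulfonyl)phosphoramide (10 mol %, enantiomer giving the (7S,8R,7'S,8'R) product), water-saturated CH2Cl2, −20 °C to 0 °C; Et3N quench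
Reagents that add atoms: none
Why: Proposed new method: a catalytic asymmetric double hydroalkoxylation (cycloisomerisation) in which the chiral acid protonates C8 of one p-hydroxystyrene unit, so that it reacts as its p-quinone methide tautomer, while the phosphoryl oxygen of the same catalyst hydrogen-bonds the C9' hydroxyl that closes on C7 in a 5-exo oxa-1,6-addition (this sets C8 and C7 in the chiral pocket, aryl trans to CH2OH); oxolane 8 is then protonated at C8' and the C9 hydroxyl closes on C7', which is possible only for the cis-fused bicycle (sets C8') with the aryl on the convex face (sets C7'); the closest known reactions are confined chiral Brønsted acid-catalysed intramolecular hydroalkoxylation of alkenes and chiral phosphoric acid-catalysed additions to p-quinone methides generated in situ from hydroxystyrenes, and the ring closures mirror those of the bis-quinone methide in the oxidative dimerisation of sinapyl alcohol.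

Step 6
Reactants: 9 (+)-syringaresinol (7S,8R,7'S,8'R)
Product: 11 ciwujiatone (7S,8R,8'R), via bicyclic hemiketal 10 (not isolated)
Conditions: DDQ (0.9 equiv), MeCN/H2O 9:1, −10 °C; unreacted 9 recovered
Reagents that add atoms: water O
Why: DDQ benzylic oxidation of a p-hydroxybenzyl ether (the reactivity of oxidative PMB-ether cleavage): two-electron oxidation gives the alkoxy p-quinone methide at C7', water adds to give hemiketal 10, which collapses to the aryl ketone and frees the C9 hydroxyl; the two benzylic sites of C2-symmetric 9 are equivalent, so one constitutional product forms, and C7, C8 and C8' are untouched (C8', now α to the ketone, is not epimerised under these non-basic conditions).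

**Compound list**

1 | syringaldehyde (4-hydroxy-3,5-dimethoxybenzaldehyde) | COc1cc(C=O)cc(OC)c1O | starting material
2 | 4-(allyloxy)-3,5-dimethoxybenzaldehyde | C=CCOc1c(OC)cc(C=O)cc1OC | intermediate
3 | diethyl succinate | CCOC(=O)CCC(=O)OCC | starting material
4 | dipotassium (2E,3E)-2,3-bis[(4-allyloxy-3,5-dimethoxyphenyl)methylidene]butanedioate (not isolated) | [K+].[K+].[O-]C(=O)/C(=C/c1cc(OC)c(OCC=C)c(OC)c1)C(\C([O-])=O)=C/c1cc(OC)c(OCC=C)c(OC)c1 | intermediate
5 | dimethyl (2E,3E)-2,3-bis[(4-allyloxy-3,5-dimethoxyphenyl)methylidene]butanedioate | COC(=O)/C(=C/c1cc(OC)c(OCC=C)c(OC)c1)C(\C(=O)OC)=C/c1cc(OC)c(OCC=C)c(OC)c1 | intermediate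
6 | (2E,3E)-2,3-bis[(4-allyloxy-3,5-dimethoxyphenyl)methylidene]butane-1,4-diol | OC/C(=C/c1cc(OC)c(OCC=C)c(OC)c1)C(\CO)=C/c1cc(OC)c(OCC=C)c(OC)c1 | intermediate
7 | (2E,3E)-2,3-bis[(4-hydroxy-3,5-dimethoxyphenyl)methylidene]butane-1,4-diol (achiral; aryl trans to CH2OH on both alkenes) | OC/C(=C/c1cc(OC)c(O)c(OC)c1)C(\CO)=C/c1cc(OC)c(O)c(OC)c1 | intermediate
8 | [(2S,3R,4E)-2-(4-hydroxy-3,5-dimethoxyphenyl)-4-[(4-hydroxy-3,5-dimethoxyphenyl)methylidene]oxolan-3-yl]methanol (not isolated; aryl and CH2OH trans) | OC[C@@H]1[C@@H](c2cc(OC)c(O)c(OC)c2)OC/C1=C/c3cc(OC)c(O)c(OC)c3 | intermediate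
9 | (+)-syringaresinol, 4,4'-[(1S,3aR,4S,6aR)-tetrahydro-1H,3H-furo[3,4-c]furan-1,4-diyl]bis(2,6-dimethoxyphenol) (7S,8R,7'S,8'R; cis-fused, both aryls on the convex face) | COc1cc([C@H]2OC[C@@H]3[C@@H](c4cc(OC)c(O)c(OC)c4)OC[C@H]23)cc(OC)c1O | intermediate
10 | (7S,8R,8'R)-7'-hydroxysyringaresinol, the bicyclic hemiketal (not isolated; either configuration at the hemiketal carbon) | COc1cc(C2(O)OC[C@@H]3[C@@H](c4cc(OC)c(O)c(OC)c4)OC[C@H]23)cc(OC)c1O | intermediate
11 | ciwujiatone, (4-hydroxy-3,5-dimethoxyphenyl)[(3R,4R,5S)-5-(4-hydroxy-3,5-dimethoxyphenyl)-4-(hydroxymethyl)oxolan-3-yl]methanone (7S,8R,8'R; aryl trans to CH2OH, CH2OH cis to aroyl) | COc1cc(C(=O)[C@H]2CO[C@H](c3cc(OC)c(O)c(OC)c3)[C@H]2CO)cc(OC)c1O | target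

**Step count and risks**

Total steps: 6. Longest linear sequence: 6 (1 → 2 → 5 → 6 → 7 → 9 → 11).

Three steps most likely to fail:

1. Step 5 (the new cycloisomerisation). Possible failure modes:
   - acid ionisation of the allylic C9–OH, leading to dehydrative ether formation;
   - protonation at C7 instead of C8, giving a 2,5-dihydrofuran isomer through the vinylogous quinone methide;
   - Friedel–Crafts closure to an aryldihydronaphthalene;
   - low enantioselectivity.

   The wet solvent is meant to keep the first two pathways reversible so that material drains to the saturated bicycle 9. Fallback with known chemistry, setting out from 1 and coming back at 9: Knoevenagel–Doebner condensation of 1 with monoethyl malonate (pyridine, piperidine) gives ethyl (E)-sinapate F1. i-Bu2AlH reduction gives sinapyl alcohol F2. Oxidative dehydrodimerisation with CuSO4 under air in aqueous buffer (8–8' radical coupling, then two spontaneous oxa-1,6 ring closures of the bis-quinone methide) gives racemic syringaresinol, that is 9 as a 1:1 mixture with (−)-syringaresinol F3. Preparative HPLC on a cellulose tris(3,5-dimethylphenylcarbamate) phase delivers 9, at the cost of at most 50 % yield in the resolution.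

2. Step 6 (mono-oxidation of 9). The product still carries one oxidisable benzylic ether, so a second oxidation to the doubly ring-opened diketone diol competes statistically (about 45 % of 11 plus recovered 9 is expected at best), and DDQ may also attack the free phenols. Fallback, setting out from 9 and coming back at 11: monoacetylation (Ac2O 1 equiv, pyridine; di- and unacetylated material recycled) gives 4-O-acetylsyringaresinol F4. DDQ in wet MeCN then oxidises only the benzylic ether of the ring that still has a free phenol, giving O-acetylciwujiatone F5. NH4OAc in aqueous MeOH removes the aryl acetate without base and gives 11.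

3. Step 2 (one-pot double Stobbe condensation). The second condensation needs the dianion of the half-ester and can be sluggish and low-yielding, and the strong base may isomerise allyl to propenyl ethers. Fallback, setting out from 2 and coming back at 6: Horner–Wadsworth–Emmons reaction of 2 with diethyl 2-(diethoxyphosphoryl)succinate (NaH, THF) gives diethyl (E)-2-[(4-allyloxy-3,5-dimethoxyphenyl)methylidene]butanedioate F6. A single Stobbe condensation of F6 with a second equivalent of 2 (KOt-Bu, t-BuOH) gives the bis-arylidene half-ester F7. MeI/K2CO3 in DMF gives the ethyl methyl diester F8. i-Bu2AlH reduction gives 6.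

**Further compounds**

F1 | step 5 | ethyl (E)-sinapate | CCOC(=O)/C=C/c1cc(OC)c(O)c(OC)c1
F2 | step 5 | sinapyl alcohol | OC/C=C/c1cc(OC)c(O)c(OC)c1
F3 | step 5 | (−)-syringaresinol (7R,8S,7'R,8'S) | COc1cc([C@@H]2OC[C@H]3[C@H](c4cc(OC)c(O)c(OC)c4)OC[C@@H]23)cc(OC)c1O
F4 | step 6 | 4-O-acetyl-(+)-syringaresinol | COc1cc([C@H]2OC[C@@H]3[C@@H](c4cc(OC)c(OC(C)=O)c(OC)c4)OC[C@H]23)cc(OC)c1O
F5 | step 6 | O-acetylciwujiatone (acetate on the aryl at C7) | COc1cc(C(=O)[C@H]2CO[C@H](c3cc(OC)c(OC(C)=O)c(OC)c3)[C@H]2CO)cc(OC)c1O
F6 | step 2 | diethyl (E)-2-[(4-allyloxy-3,5-dimethoxyphenyl)methylidene]butanedioate | CCOC(=O)/C(CC(=O)OCC)=C/c1cc(OC)c(OCC=C)c(OC)c1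
F7 | step 2 | (2E,3E)-2,3-bis[(4-allyloxy-3,5-dimethoxyphenyl)methylidene]butanedioic acid monoethyl ester | CCOC(=O)/C(=C/c1cc(OC)c(OCC=C)c(OC)c1)C(\C(=O)O)=C/c1cc(OC)c(OCC=C)c(OC)c1
F8 | step 2 | ethyl methyl (2E,3E)-2,3-bis[(4-allyloxy-3,5-dimethoxyphenyl)methylidene]butanedioate | CCOC(=O)/C(=C/c1cc(OC)c(OCC=C)c(OC)c1)C(\C(=O)OC)=C/c1cc(OC)c(OCC=C)c(OC)c1
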